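Ring B is a hexasubstituted phloroglucinol, and its three oxygens at C2', C4' and C6' map onto a ketene carbonyl, a siloxyalkyne oxygen and the alkoxy group of a 3-alkoxycyclobutenone. The route therefore rests on a thermal cyclobutenone–siloxyalkyne benzannulation that forms C1'–C2', C2'–C3' and C4'–C5' and closes ring B next to the finished, protected ring A in one operation, leaving only C5' open for the isobutyryl group. The precursor is a racemic 3-benzyloxycyclobut-2-enone that carries the ring A benzyl unit (acetyl, methoxy, methyl, two benzyl ethers) at C4; its partner is the isopentyl-substituted triisopropylsiloxyalkyne.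

Key step: step 10

Remarks on the chemistry:
- Locants: ring A is the acetyl-bearing ring; ring B carries primed locants, C1' being the carbon bonded to the bridging CH2.
- Design choice: the oxygen at C3 of the cyclobutenone (later the C6' oxygen) carries benzyl, brought in with benzyl ethynyl ether. All three protecting groups then fall in one neutral hydrogenolysis, and the ring A methyl ether never meets a dealkylating Lewis acid; a plain alkyl ether at C6' could not be removed reliably beside it.
- Stereochemistry: the target has no stereocenter. The only stereocenter of the route, C4 of the cyclobutenone, is racemic and disappears in step 10.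

Step 1
Reactants: 1 2,4,6-trihydroxytoluene
Product: 2 1-(2,4,6-trihydroxy-3-methylphenyl)ethan-1-one
Conditions: Ac2O (1.05 equiv), BF3·OEt2, EtOAc, 0 °C → rt; aqueous work-up
Reagents that add atoms: acetic anhydride, CC(=O)OC(C)=O
Why: Friedel–Crafts C-acetylation of a phloroglucinol, in which the two open ring carbons are equivalent and the first acyl group deactivates the ring against a second acylation.

Step 2
Reactants: 2 1-(2,4,6-trihydroxy-3-methylphenyl)ethan-1-one
Product: 3 1-(2,6-dihydroxy-4-methoxy-3-methylphenyl)ethan-1-one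
Conditions: Me2SO4 (1.0 equiv), K2CO3 (1.0 equiv), acetone, rt
Reagents that add atoms: dimethyl sulfate, COS(=O)(=O)OC
Why: Williamson O-methylation that should select the hydroxyl para to the acetyl group, the most acidic one and the only one that cannot hydrogen-bond to the carbonyl oxygen.

Step 3
Reactants: 3 1-(2,6-dihydroxy-4-methoxy-3-methylphenyl)ethan-1-one
Product: 5 3-acetyl-2,4-dihydroxy-6-methoxy-5-methylbenzaldehyde, via chloromethyl ether 4 (not isolated)
Conditions: Cl2CHOMe, TiCl4, CH2Cl2, −10 °C → rt; aq. HCl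
Reagents that add atoms: dichloromethyl methyl ether, COC(Cl)Cl; water, O
Why: Rieche formylation at the single unsubstituted ring carbon, which lies ortho to a titanium-bound phenoxide and is activated by three oxygens, followed by hydrolysis of the chloromethyl ether on work-up.

Step 4
Reactants: 5 3-acetyl-2,4-dihydroxy-6-methoxy-5-methylbenzaldehyde
Product: 6 3-acetyl-2,4-bis(benzyloxy)-6-methoxy-5-methylbenzaldehyde
Conditions: BnBr (2.5 equiv), K2CO3, DMF, 50 °C
Reagents that add atoms: benzyl bromide, BrCc1ccccc1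
Why: Williamson O-benzylation of both chelated phenols, with no ring carbon left open for C-benzylation.

Step 5
Reactants: 6 3-acetyl-2,4-bis(benzyloxy)-6-methoxy-5-methylbenzaldehyde; 7 Meldrum's acid (2,2-dimethyl-1,3-dioxane-4,6-dione)
Product: 10 3-[3-acetyl-2,4-bis(benzyloxy)-6-methoxy-5-methylphenyl]propanoic acid, via arylidene Meldrum's acid 8 (not isolated), via arylmethyl Meldrum's acid 9 (not isolated)
Conditions: HCO2H–Et3N (5:2), 95–100 °C
Reagents that add atoms: none
Why: Knoevenagel condensation, conjugate reduction of the alkylidene by formate and hydrolysis–decarboxylation of the dioxanedione run in one pot, and without a transition metal the formate buffer should touch neither the hindered aryl ketone nor the benzyl ethers.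

Step 6
Reactants: 10 3-[3-acetyl-2,4-bis(benzyloxy)-6-methoxy-5-methylphenyl]propanoic acid
Product: 11 3-[3-acetyl-2,4-bis(benzyloxy)-6-methoxy-5-methylphenyl]propanoyl chloride
Conditions: (COCl)2, cat. DMF, CH2Cl2, 0 °C → rt; concentrate, use crude at once
Reagents that add atoms: oxalyl chloride, O=C(Cl)C(Cl)=O
Why: Acid chloride formation through the catalytic Vilsmeier-type chloroiminium species under cold, neutral conditions, with immediate use so that the ortho benzyloxy group has no time to lactonise onto the acyl chloride.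

Step 7
Reactants: 12 benzyl alcohol; 13 trichloroethylene
Product: 16 benzyl ethynyl ether, via dichlorovinyl ether 14 (not isolated), via lithium alkynide 15 (not isolated)
Conditions: KH, THF, 0 °C; Cl2C=CHCl, −50 °C → rt; n-BuLi (2.2 equiv), −78 °C; H2O, −78 °C; kept as a cold solution
Reagents that add atoms: none
Why: Dichlorovinyl ether route to ynol ethers, in which alkoxide addition–elimination on trichloroethylene is followed by dehydrochlorination and chlorine–lithium exchange to the alkynide, protonated cold because benzyl ynol ethers rearrange on warming.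

Step 8
Reactants: 11 3-[3-acetyl-2,4-bis(benzyloxy)-6-methoxy-5-methylphenyl]propanoyl chloride; 16 benzyl ethynyl ether
Product: 18 4-{[3-acetyl-2,4-bis(benzyloxy)-6-methoxy-5-methylphenyl]methyl}-3-(benzyloxy)cyclobut-2-en-1-one (racemic), via arylmethylketene 17 (not isolated)
Conditions: 16 (2–3 equiv), Et3N (slow addition), CH2Cl2, 0 °C → rt
Reagents that add atoms: none
Why: Dehydrochlorination gives the monoalkylketene, which the ynol ether captures in a [2+2] cycloaddition with its nucleophilic terminal carbon on the ketene carbonyl carbon, so that benzyloxy ends at C3 and the arylmethyl group at C4, whose new stereocenter forms racemic and is erased in step 10.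

Step 9
Reactants: 19 ethyl 4-methylpentanoate
Product: 23 triisopropyl[(5-methylhex-1-yn-1-yl)oxy]silane, via tetrahedral adduct 20 (not isolated), via dibromo enolate 21 (not isolated), via lithium ynolate 22 (not isolated)
Conditions: CH2Br2, LiTMP, THF, −78 °C; LiN(SiMe3)2; n-BuLi, −78 °C → rt; i-Pr3SiCl, −78 °C → rt
Reagents that add atoms: dibromomethane, BrCBr; chlorotriisopropylsilane, CC(C)[Si](Cl)(C(C)C)C(C)C
Why: Kowalski ynolate homologation, in which the dibromomethyl ketone enolate undergoes bromine–lithium exchange and 1,2-shift of the isopentyl group to the ynolate, which the bulky silyl chloride captures on oxygen.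

Step 10
Reactants: 18 4-{[3-acetyl-2,4-bis(benzyloxy)-6-methoxy-5-methylphenyl]methyl}-3-(benzyloxy)cyclobut-2-en-1-one; 23 triisopropyl[(5-methylhex-1-yn-1-yl)oxy]silane
Product: 28 1-[2,6-bis(benzyloxy)-3-{[6-(benzyloxy)-2-hydroxy-3-(3-methylbutyl)-4-{[tri(propan-2-yl)silyl]oxy}phenyl]methyl}-4-methoxy-5-methylphenyl]ethan-1-one, via vinylketene 24 (not isolated), via vinylcyclobutenone 25 (not isolated), via dienylketene 26 (not isolated), via cyclohexadienone 27 (not isolated)
Conditions: 23 (2 equiv), toluene, 80 → 110 °C, sealed tube, argon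
Reagents that add atoms: none
Why: Danheiser benzannulation: thermal 4π electrocyclic opening of 18 gives vinylketene 24, whose ketene C=C adds the siloxyalkyne in a [2+2] cycloaddition (transient four-membered ring of 25); a second 4π opening gives dienylketene 26, which closes ring B as a six-membered carbocycle by thermal 6π electrocyclisation to 27, and enolisation delivers the phenol. The closest known reaction type is the benzannulation of cyclobutenones with alkoxy- and siloxyalkynes to resorcinol monoethers. No stereocenter is formed, and the racemic C4 centre of 18 becomes the aromatic carbon C1'. The selectivity needed is the regiochemistry of the ketene–alkyne cycloaddition, secured by the polarisation of the siloxyalkyne: its nucleophilic, isopentyl-bearing carbon bonds to the ketene carbonyl carbon, so isopentyl lies between the new C2' hydroxyl and the C4' siloxy carbon while C5' stays unsubstituted. Outward rotation of the arylmethyl group in the first opening leaves the diene terminus free for the final closure, and the neutral conditions should spare the aryl ketone and the benzyl ethers.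

Step 11
Reactants: 28 1-[2,6-bis(benzyloxy)-3-{[6-(benzyloxy)-2-hydroxy-3-(3-methylbutyl)-4-{[tri(propan-2-yl)silyl]oxy}phenyl]methyl}-4-methoxy-5-methylphenyl]ethan-1-one
Product: 29 1-[2,6-bis(benzyloxy)-3-{[6-(benzyloxy)-2,4-dihydroxy-3-(3-methylbutyl)phenyl]methyl}-4-methoxy-5-methylphenyl]ethan-1-one
Conditions: Bu4NF, AcOH, THF, 0 °C, argon
Reagents that add atoms: none
Why: Fluoride-induced cleavage of the aryl silyl ether, buffered with acetic acid so that the electron-rich resorcinol does not stand as a free phenoxide open to air oxidation.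

Step 12
Reactants: 29 1-[2,6-bis(benzyloxy)-3-{[6-(benzyloxy)-2,4-dihydroxy-3-(3-methylbutyl)phenyl]methyl}-4-methoxy-5-methylphenyl]ethan-1-one
Product: 30 1-[3-{[3-acetyl-2,4-bis(benzyloxy)-6-methoxy-5-methylphenyl]methyl}-2-(benzyloxy)-4,6-dihydroxy-5-(3-methylbutyl)phenyl]-2-methylpropan-1-one
Conditions: i-PrCOCl (1.2 equiv), TiCl4 (2.5 equiv), CH2Cl2, −78 → −20 °C; aq. HCl
Reagents that add atoms: isobutyryl chloride (2-methylpropanoyl chloride), CC(C)C(Cl)=O
Why: Friedel–Crafts acylation through the titanium phenoxide at C5', the only unsubstituted carbon of rings A and B and ortho and para to the two free hydroxyls, run cold so that the benzyl ethers and the methylene bridge should survive.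

Step 13
Reactants: 30 1-[3-{[3-acetyl-2,4-bis(benzyloxy)-6-methoxy-5-methylphenyl]methyl}-2-(benzyloxy)-4,6-dihydroxy-5-(3-methylbutyl)phenyl]-2-methylpropan-1-one
Product: 31 1-[3-{[3-acetyl-2,4-dihydroxy-6-methoxy-5-methylphenyl]methyl}-2,4,6-trihydroxy-5-(3-methylbutyl)phenyl]-2-methylpropan-1-one (CNP0238575.0)
Conditions: H2 (1 atm), 10% Pd/C, EtOAc, rt
Reagents that add atoms: none
Why: Hydrogenolysis of the three benzyl ethers under neutral conditions, which should leave the two chelated aryl ketones and the ring A methyl ether untouched.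

Compound list
1 | 2,4,6-trihydroxytoluene | Cc1c(O)cc(O)cc1O | starting material
2 | 1-(2,4,6-trihydroxy-3-methylphenyl)ethan-1-one | CC(=O)c1c(O)cc(O)c(C)c1O | intermediate
3 | 1-(2,6-dihydroxy-4-methoxy-3-methylphenyl)ethan-1-one | COc1cc(O)c(C(C)=O)c(O)c1C | intermediate
4 | 1-{3-[chloro(methoxy)methyl]-2,6-dihydroxy-4-methoxy-5-methylphenyl}ethan-1-one (racemic; formed in the flask in step 3) | COc1c(C)c(O)c(C(C)=O)c(O)c1C(Cl)OC | intermediate
5 | 3-acetyl-2,4-dihydroxy-6-methoxy-5-methylbenzaldehyde | COc1c(C)c(O)c(C(C)=O)c(O)c1C=O | intermediate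
6 | 3-acetyl-2,4-bis(benzyloxy)-6-methoxy-5-methylbenzaldehyde | COc1c(C)c(OCc2ccccc2)c(C(C)=O)c(OCc2ccccc2)c1C=O | intermediate
7 | Meldrum's acid (2,2-dimethyl-1,3-dioxane-4,6-dione) | CC1(C)OC(=O)CC(=O)O1 | starting material
8 | 5-{[3-acetyl-2,4-bis(benzyloxy)-6-methoxy-5-methylphenyl]methylidene}-2,2-dimethyl-1,3-dioxane-4,6-dione (formed in the flask in step 5) | CC1(C)OC(=O)C(=Cc2c(OC)c(C)c(OCc3ccccc3)c(C(C)=O)c2OCc2ccccc2)C(=O)O1 | intermediate
9 | 5-{[3-acetyl-2,4-bis(benzyloxy)-6-methoxy-5-methylphenyl]methyl}-2,2-dimethyl-1,3-dioxane-4,6-dione (formed in the flask in step 5) | CC1(C)OC(=O)C(Cc2c(OC)c(C)c(OCc3ccccc3)c(C(C)=O)c2OCc2ccccc2)C(=O)O1 | intermediate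
10 | 3-[3-acetyl-2,4-bis(benzyloxy)-6-methoxy-5-methylphenyl]propanoic acid | COc1c(C)c(OCc2ccccc2)c(C(C)=O)c(OCc2ccccc2)c1CCC(=O)O | intermediate
11 | 3-[3-acetyl-2,4-bis(benzyloxy)-6-methoxy-5-methylphenyl]propanoyl chloride | COc1c(C)c(OCc2ccccc2)c(C(C)=O)c(OCc2ccccc2)c1CCC(Cl)=O | intermediate
12 | benzyl alcohol | OCc1ccccc1 | starting material
13 | trichloroethylene | ClC=C(Cl)Cl | starting material
14 | benzyl (E)-1,2-dichloroethenyl ether (formed in the flask in step 7) | Cl/C=C(/Cl)OCc1ccccc1 | intermediate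
15 | lithium (benzyloxy)ethynide (formed in the flask in step 7) | [Li]C#COCc1ccccc1 | intermediate
16 | benzyl ethynyl ether, [(ethynyloxy)methyl]benzene | C#COCc1ccccc1 | intermediate
17 | 3-[3-acetyl-2,4-bis(benzyloxy)-6-methoxy-5-methylphenyl]prop-1-en-1-one, the arylmethylketene (formed in the flask in step 8) | COc1c(C)c(OCc2ccccc2)c(C(C)=O)c(OCc2ccccc2)c1CC=C=O | intermediate
18 | 4-{[3-acetyl-2,4-bis(benzyloxy)-6-methoxy-5-methylphenyl]methyl}-3-(benzyloxy)cyclobut-2-en-1-one (racemic) | COc1c(C)c(OCc2ccccc2)c(C(C)=O)c(OCc2ccccc2)c1CC1C(=O)C=C1OCc1ccccc1 | intermediate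
19 | ethyl 4-methylpentanoate | CCOC(=O)CCC(C)C | starting material
20 | lithium 1,1-dibromo-2-ethoxy-5-methylhexan-2-olate (racemic; formed in the flask in step 9) | CCOC([O-])(CCC(C)C)C(Br)Br.[Li+] | intermediate
21 | lithium 1,1-dibromo-5-methylhex-1-en-2-olate (formed in the flask in step 9) | CC(C)CCC([O-])=C(Br)Br.[Li+] | intermediate
22 | lithium 5-methylhex-1-yn-1-olate (formed in the flask in step 9) | CC(C)CCC#C[O-].[Li+] | intermediate
23 | triisopropyl[(5-methylhex-1-yn-1-yl)oxy]silane | CC(C)CCC#CO[Si](C(C)C)(C(C)C)C(C)C | intermediate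
24 | (3Z)-5-[3-acetyl-2,4-bis(benzyloxy)-6-methoxy-5-methylphenyl]-3-(benzyloxy)penta-1,3-dien-1-one, the vinylketene (formed in the flask in step 10) | O=C=C/C(OCc1ccccc1)=C/Cc1c(OC)c(C)c(OCc2ccccc2)c(C(C)=O)c1OCc1ccccc1 | intermediate
25 | 4-[(1Z)-3-[3-acetyl-2,4-bis(benzyloxy)-6-methoxy-5-methylphenyl]-1-(benzyloxy)prop-1-en-1-yl]-2-(3-methylbutyl)-3-{[tri(propan-2-yl)silyl]oxy}cyclobut-2-en-1-one (racemic; formed in the flask in step 10) | O=C1C(CCC(C)C)=C(O[Si](C(C)C)(C(C)C)C(C)C)C1/C(OCc1ccccc1)=C/Cc1c(OC)c(C)c(OCc2ccccc2)c(C(C)=O)c1OCc1ccccc1 | intermediate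
26 | (3E,5Z)-7-[3-acetyl-2,4-bis(benzyloxy)-6-methoxy-5-methylphenyl]-5-(benzyloxy)-2-(3-methylbutyl)-3-{[tri(propan-2-yl)silyl]oxy}hepta-1,3,5-trien-1-one, the dienylketene (formed in the flask in step 10) | O=C=C(CCC(C)C)/C(O[Si](C(C)C)(C(C)C)C(C)C)=C\C(OCc1ccccc1)=C\Cc1c(OC)c(C)c(OCc2ccccc2)c(C(C)=O)c1OCc1ccccc1 | intermediate
27 | 6-{[3-acetyl-2,4-bis(benzyloxy)-6-methoxy-5-methylphenyl]methyl}-5-(benzyloxy)-2-(3-methylbutyl)-3-{[tri(propan-2-yl)silyl]oxy}cyclohexa-2,4-dien-1-one (racemic; formed in the flask in step 10) | O=C1C(CCC(C)C)=C(O[Si](C(C)C)(C(C)C)C(C)C)C=C(OCc2ccccc2)C1Cc1c(OC)c(C)c(OCc2ccccc2)c(C(C)=O)c1OCc1ccccc1 | intermediate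
28 | 1-[2,6-bis(benzyloxy)-3-{[6-(benzyloxy)-2-hydroxy-3-(3-methylbutyl)-4-{[tri(propan-2-yl)silyl]oxy}phenyl]methyl}-4-methoxy-5-methylphenyl]ethan-1-one | c1ccccc1COc1cc(O[Si](C(C)C)(C(C)C)C(C)C)c(CCC(C)C)c(O)c1Cc1c(OC)c(C)c(OCc2ccccc2)c(C(C)=O)c1OCc1ccccc1 | intermediate
29 | 1-[2,6-bis(benzyloxy)-3-{[6-(benzyloxy)-2,4-dihydroxy-3-(3-methylbutyl)phenyl]methyl}-4-methoxy-5-methylphenyl]ethan-1-one | c1ccccc1COc1cc(O)c(CCC(C)C)c(O)c1Cc1c(OC)c(C)c(OCc2ccccc2)c(C(C)=O)c1OCc1ccccc1 | intermediate
30 | 1-[3-{[3-acetyl-2,4-bis(benzyloxy)-6-methoxy-5-methylphenyl]methyl}-2-(benzyloxy)-4,6-dihydroxy-5-(3-methylbutyl)phenyl]-2-methylpropan-1-one | c1ccccc1COc1c(C(=O)C(C)C)c(O)c(CCC(C)C)c(O)c1Cc1c(OC)c(C)c(OCc2ccccc2)c(C(C)=O)c1OCc1ccccc1 | intermediate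
31 | 1-[3-{[3-acetyl-2,4-dihydroxy-6-methoxy-5-methylphenyl]methyl}-2,4,6-trihydroxy-5-(3-methylbutyl)phenyl]-2-methylpropan-1-one (CNP0238575.0) | COc1c(C)c(O)c(C(C)=O)c(O)c1Cc1c(O)c(CCC(C)C)c(O)c(C(=O)C(C)C)c1O | target

Total step count: 13.
Longest linear sequence: 11 steps (steps 1–6, 8, 10–13); steps 7 and 9 are side branches.

Steps most likely to fail

Step 10 (key benzannulation). The vinylogous-ester-stabilised cyclobutenone may open slowly, so that at the temperature needed the siloxyalkyne isomerises or the vinylketene dimerises before cross-cycloaddition, or the cascade stalls before the 6π closure. The fallback sets out from 3 and comes back at 31. It joins two complete rings through the methylene bridge by Mannich base and ortho-quinone methide coupling, the established way to unsymmetrical methylene-bridged acylphloroglucinols. Aminomethylation of 3 at its single open ring carbon with dimethylmethylideneammonium iodide should give the Mannich base 1-{3-[(dimethylamino)methyl]-2,6-dihydroxy-4-methoxy-5-methylphenyl}ethan-1-one F1. Ring B is made from commercial phloroglucinol: Friedel–Crafts isobutyrylation (i-PrCOCl, AlCl3, PhNO2) to 2-methyl-1-(2,4,6-trihydroxyphenyl)propan-1-one F2, C-prenylation (prenyl bromide, aq. KOH) to 2-methyl-1-[2,4,6-trihydroxy-3-(3-methylbut-2-en-1-yl)phenyl]propan-1-one F3, and hydrogenation (H2, Pd/C) to 2-methyl-1-[2,4,6-trihydroxy-3-(3-methylbutyl)phenyl]propan-1-one F4. Heating F1 with F4 in dioxane should expel dimethylamine, and the quinone methide of ring A should be trapped by the last open ring carbon of F4 to give 31.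

Step 8 (ketene–ynol ether cycloaddition). Sigmatropic rearrangement or hydration of the benzyl ynol ether, or dimerisation of the monoalkylketene, may outrun the cross-[2+2] cycloaddition. The fallback sets out from 11 and comes back at 31. It replaces 16 by commercial ethoxyacetylene, the standard ketenophile for this cycloaddition, and changes the end game to a Lewis acid dealkylation. Acid chloride 11, ethoxyacetylene and Et3N should give 4-{[3-acetyl-2,4-bis(benzyloxy)-6-methoxy-5-methylphenyl]methyl}-3-ethoxycyclobut-2-en-1-one F5. Benzannulation with 23 as in step 10 should give 1-[2,6-bis(benzyloxy)-3-{[6-ethoxy-2-hydroxy-3-(3-methylbutyl)-4-{[tri(propan-2-yl)silyl]oxy}phenyl]methyl}-4-methoxy-5-methylphenyl]ethan-1-one F6. Bu4NF with AcOH should give 1-[2,6-bis(benzyloxy)-3-{[6-ethoxy-2,4-dihydroxy-3-(3-methylbutyl)phenyl]methyl}-4-methoxy-5-methylphenyl]ethan-1-one F7, and acylation as in step 12 should give 1-[3-{[3-acetyl-2,4-bis(benzyloxy)-6-methoxy-5-methylphenyl]methyl}-2-ethoxy-4,6-dihydroxy-5-(3-methylbutyl)phenyl]-2-methylpropan-1-one F8. BCl3 in CH2Cl2 (−78 → 0 °C) should then cleave the two benzyl ethers and the ethyl ether, all ortho to a ketone carbonyl, to give 31. The price is a less certain last step, since the ring A methyl ether has to be spared.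

Step 12 (acylation at C5'). The Lewis acid may strip benzyl groups and re-attach them at C5', or protonation of the very electron-rich ring B at C1' may break the methylene bridge, before C-acylation takes place. The fallback sets out from 29 and comes back at 31. It removes the benzyl groups first and acylates the free polyphenol in the classical way for phloroglucinols. Hydrogenolysis of 29 (H2, Pd/C, EtOAc) should give 1-[2,6-dihydroxy-4-methoxy-3-methyl-5-{[2,4,6-trihydroxy-3-(3-methylbutyl)phenyl]methyl}phenyl]ethan-1-one F9. Isobutyryl chloride with AlCl3 in nitrobenzene at rt should then acylate C5', the only open ring carbon, to give 31.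

Further compounds
F1 | step 10 | 1-{3-[(dimethylamino)methyl]-2,6-dihydroxy-4-methoxy-5-methylphenyl}ethan-1-one | COc1c(CN(C)C)c(O)c(C(C)=O)c(O)c1C
F2 | step 10 | 2-methyl-1-(2,4,6-trihydroxyphenyl)propan-1-one | CC(C)C(=O)c1c(O)cc(O)cc1O
F3 | step 10 | 2-methyl-1-[2,4,6-trihydroxy-3-(3-methylbut-2-en-1-yl)phenyl]propan-1-one | CC(C)C(=O)c1c(O)cc(O)c(CC=C(C)C)c1O
F4 | step 10 | 2-methyl-1-[2,4,6-trihydroxy-3-(3-methylbutyl)phenyl]propan-1-one | CC(C)C(=O)c1c(O)cc(O)c(CCC(C)C)c1O
F5 | step 8 | 4-{[3-acetyl-2,4-bis(benzyloxy)-6-methoxy-5-methylphenyl]methyl}-3-ethoxycyclobut-2-en-1-one (racemic) | COc1c(C)c(OCc2ccccc2)c(C(C)=O)c(OCc2ccccc2)c1CC1C(=O)C=C1OCC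
F6 | step 8 | 1-[2,6-bis(benzyloxy)-3-{[6-ethoxy-2-hydroxy-3-(3-methylbutyl)-4-{[tri(propan-2-yl)silyl]oxy}phenyl]methyl}-4-methoxy-5-methylphenyl]ethan-1-one | CCOc1cc(O[Si](C(C)C)(C(C)C)C(C)C)c(CCC(C)C)c(O)c1Cc1c(OC)c(C)c(OCc2ccccc2)c(C(C)=O)c1OCc1ccccc1
F7 | step 8 | 1-[2,6-bis(benzyloxy)-3-{[6-ethoxy-2,4-dihydroxy-3-(3-methylbutyl)phenyl]methyl}-4-methoxy-5-methylphenyl]ethan-1-one | CCOc1cc(O)c(CCC(C)C)c(O)c1Cc1c(OC)c(C)c(OCc2ccccc2)c(C(C)=O)c1OCc1ccccc1
F8 | step 8 | 1-[3-{[3-acetyl-2,4-bis(benzyloxy)-6-methoxy-5-methylphenyl]methyl}-2-ethoxy-4,6-dihydroxy-5-(3-methylbutyl)phenyl]-2-methylpropan-1-one | CCOc1c(C(=O)C(C)C)c(O)c(CCC(C)C)c(O)c1Cc1c(OC)c(C)c(OCc2ccccc2)c(C(C)=O)c1OCc1ccccc1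
F9 | step 12 | 1-[2,6-dihydroxy-4-methoxy-3-methyl-5-{[2,4,6-trihydroxy-3-(3-methylbutyl)phenyl]methyl}phenyl]ethan-1-one | COc1c(C)c(O)c(C(C)=O)c(O)c1Cc1c(O)cc(O)c(CCC(C)C)c1O
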